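Follow the target. Here is what stands and what is asked.

in all of them: starting material 0.50 M
- Tuesday's: second substrate 0.25 M; reagent 0.81 M; precatalyst 1 mM; run made earlier
- Saturday's: second substrate 0.25 M; reagent 0.96 M; precatalyst 1 mM; run made earlier
- elm: second substrate 0.250 M; reagent 0.650 M; precatalyst 1.0 mM; time 30 min
- birch: second substrate 0.250 M; reagent 0.780 M; precatalyst 1.0 mM; time 30 min

- Tuesday's (time / min: target / %, starting material / %): 4.00: 3.4, 93.6; 8.00: 10.7, 80.2; 12.0: 14.8, 66.4; 15.0: 18.5, 57.3
- Saturday's (time / min: target / %, starting material / %): 2.00: 0.6, 99.1; 5.00: 7.1, 89.6; 10.0: 14.3, 69.2; 15.0: 18.5, 50.4

(scatter of a reading: 0.5 percentage points)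

1. which of the two there is more of at the end, elm (target / over-reaction product)
2. which of the two there is more of at the end, birch (target / over-reaction product)
3. final target, as a percentage of the starting material charged, in elm
4. final target, as a percentage of the starting material charged, in birch

- the earlier runs were read with a standard deviation of 0.5 percentage points

We draw the curve first. It starts flat: Saturday's flask has lost 0.900% of its starting material by 2.00 min, and we take that as the knee. Over the last three readings, the fall per molar reagent is 0.0404 /min/M of the charge on Tuesday and 0.0408 /min/M on Saturday. So we read the slope after the knee as going with reagent: 0.0264 /min in elm and 0.0317 /min in birch.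

We assume that the unaccounted starting material is over-reaction product, and that reagent carries both the making and the loss of target. Reagent then cancels from target gained per starting material consumed. That gain is one minus target over a ceiling, the level where making equals loss, which is the inverse of a selectivity factor. Over those same readings, Tuesday gives 22.1% and Saturday 18.0%, so we carry the target ceiling 20.1%.

The crossing also belongs to conversion. Over-reaction product is behind target at 19.8% conversion on Tuesday and ahead at 30.8% on Saturday. At its slope after the knee, elm reaches that upper conversion near 13.7 min and birch near 11.7 min. We therefore expect over-reaction product ahead in both flasks, with target near the ceiling in both.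

The forecast agrees on the order but not on target: over-reaction product in elm and over-reaction product in birch, with target 24% and 23% against our ceiling of 20.1%. It says: “Lower reagent only delays the crossover”.

Elm ends with target at 22.5% and over-reaction product at 30.6%; birch ends at 22.7% and 39.7%.

    starting material + free catalyst ⇌ catalyst intermediate A (K = 3.50 /M, k = 11.0 /M/s)
    reagent + target → over-reaction product (k = 0.00620 /M/s)
    precatalyst → free catalyst (k = 0.00170 /s)
    reagent + catalyst intermediate B → free catalyst + second product (k = 3.80 /M/s)
    second substrate + free catalyst ⇌ catalyst intermediate B (K = 3.60 /M, k = 330 /M/s)
    reagent + catalyst intermediate A → free catalyst + target (k = 2.50 /M/s)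

In elm, the loss step alone, at charged reagent, gives target a half-life of 2.9 min, shorter than the 30 min run. Elm's target stands 2.4 points above our ceiling, which was read from scattered readings. In the scheme, target is made through catalyst intermediate A and lost without catalyst. Holding the share of catalyst in that intermediate, we therefore scale the ceiling with precatalyst. For the neighbour of birch charged with 0.0017 M of precatalyst, we reckon it at 34.2%. That neighbour ends below this, with target at 31.1% and reagent at 2.0% of its charge.

The data were computed with constants of no real substance; the scatter is artificial.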